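## Retrosynthetic overview

1. The strategy rests on the C8 (tertiary OH) / C9 (secondary OH) cis-diol inside the ten-membered ring C1–C10, next to the C7 lactone oxygen. This is a pinacol retron: cutting C8–C9 gives an open-chain C9 aldehyde / C8 β-keto ester (C17–C19 methyl ester).
2. The keto aldehyde is joined at C4–C5 by B-alkyl Suzuki coupling of a cyclohexane fragment (C1–C4, C9–C15, C20) with a D-tartrate-derived enol triflate keto ester (C5–C8, C16–C19).
3. The six-membered ring C1/C10–C14 is made first by an endo Diels–Alder reaction that sets C1, C10 and C11. C12–O and the 13,14-epoxide follow by carboxylate-delivered, then hydroxyl-directed, oxygenation on the C2 face.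
4. Ring order: six-membered ring, then epoxide, then ten-membered ring (pinacol), then γ-lactone C7–O–C19. C6–Cl is introduced after the lactone by inversion of the epimeric allylic alcohol.

Key step: step 20

Remarks on the chemistry (assumptions):
- Locants C1–C20 are those used in the overview (C15 = methyl on C1, C16 = exocyclic methylene, C18 = methyl on C17, C20 = methyl on C11).
- The enantiomer of the oxazaborolidinium catalyst in step 3 is the one that gives the configuration drawn for 6.
- C17 is labile in the β-keto esters and is not controlled in the pinacol step. It is drawn without configuration in 24–31 (epimer mixture) and is set thermodynamically in step 23.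
- The 8,9-diol is masked as an acetonide after the key step, because the free C9 hydroxyl would otherwise compete with the C7 hydroxyl for γ-lactonization onto C19.

## Route

Step 1
Reactants: 1 2,2-dimethoxyacetaldehyde; 2 ethyl 2-(triphenylphosphoranylidene)propanoate
Product: 3 ethyl (E)-4,4-dimethoxy-2-methylbut-2-enoate
Conditions: CH2Cl2/H2O, rt
Reagents that add atoms: none
Why: Wittig olefination with a stabilized ylide gives the (E)-trisubstituted enoate (ester trans to the acetal carbon), the geometry that later places C2 and C9 trans on the six-membered ring.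

Step 2
Reactants: 3 ethyl (E)-4,4-dimethoxy-2-methylbut-2-enoate
Product: 4 ethyl (E)-2-methyl-4-oxobut-2-enoate
Conditions: Amberlyst-15, acetone/H2O, rt
Reagents that add atoms: water, O
Why: Acid-catalysed acetal hydrolysis frees the conjugated aldehyde without touching the alkene geometry or the ester.

Step 3
Reactants: 4 ethyl (E)-2-methyl-4-oxobut-2-enoate; 5 (E)-penta-1,3-diene
Product: 6 ethyl (1S,5S,6S)-6-formyl-1,5-dimethylcyclohex-3-ene-1-carboxylate
Conditions: 3,3-diphenyl-1-(o-tolyl)tetrahydropyrrolo[1,2-c][1,3,2]oxazaborole (20 mol%, the enantiomer that gives 6) activated with HNTf2, 5 (3 equiv), CH2Cl2, −78 to −40 °C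
Reagents that add atoms: none
Why: Catalytic enantioselective Diels–Alder reaction of an aldehyde-activated dienophile: the unsubstituted diene terminus bonds to the aldehyde β-carbon (C1) and the methyl-bearing terminus to C10 ("ortho" adduct), the endo position of the bound formyl group puts C9 cis to the C11 methyl, the (E)-dienophile puts the C1 methyl cis and the ester (C2) trans to C9, and the catalyst sets the absolute configuration.

Step 4
Reactants: 6 ethyl (1S,5S,6S)-6-formyl-1,5-dimethylcyclohex-3-ene-1-carboxylate
Product: 7 ethyl (1S,5S,6S)-6-(dimethoxymethyl)-1,5-dimethylcyclohex-3-ene-1-carboxylate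
Conditions: HC(OMe)3, PPTS (5 mol%), MeOH, rt
Reagents that add atoms: trimethyl orthoformate, COC(OC)OC
Why: Acid-catalysed acetalization masks the epimerizable C9 aldehyde as a base-stable dimethyl acetal that is carried to step 19.

Step 5
Reactants: 7 ethyl (1S,5S,6S)-6-(dimethoxymethyl)-1,5-dimethylcyclohex-3-ene-1-carboxylate
Product: 8 (1S,5S,6S)-6-(dimethoxymethyl)-1,5-dimethylcyclohex-3-ene-1-carboxylic acid
Conditions: KOH, EtOH/H2O, 80 °C; then 1 M KHSO4 to pH 4, 0 °C
Reagents that add atoms: potassium hydroxide, [K+].[OH-]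
Why: Saponification of the hindered ester is safe because the α-carbon is quaternary and the acetal is inert to base.

Step 6
Reactants: 8 (1S,5S,6S)-6-(dimethoxymethyl)-1,5-dimethylcyclohex-3-ene-1-carboxylic acid
Product: 9 iodolactone, 2-(dimethoxymethyl)-4-iodo-1,3-dimethyl-6-oxabicyclo[3.2.1]octan-7-one (C2 carboxyl bridged to C13–O, C12–I anti to it)
Conditions: I2, NaHCO3, THF/H2O, 0 °C to rt, dark
Reagents that add atoms: iodine, II
Why: Iodolactonization delivers the carboxylate oxygen to the alkene on the ring face that carries C2 and iodine to the opposite face, so the new C–O bond is fixed on the face required for C12–O and the epoxide.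

Step 7
Reactants: 9 iodolactone
Product: 11 epoxy Weinreb amide (C2 = N-methoxy-N-methylamide; 12,13-epoxide on the C2 face; C9 dimethyl acetal), via iodohydrin amide 10 (not isolated)
Conditions: MeNHOMe·HCl, i-PrMgCl, THF, −20 to 0 °C; then K2CO3, MeOH, rt
Reagents that add atoms: N,O-dimethylhydroxylamine hydrochloride, CNOC.Cl
Why: Aminolysis of the strained lactone by the magnesium amide frees the C13 alkoxide, which displaces the anti iodide (intramolecular Williamson reaction) to give the 12,13-epoxide on the C2 face; a regioisomeric iodolactone would converge on the same epoxide.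

Step 8
Reactants: 11 epoxy Weinreb amide
Product: 12 vinyl ketone (C2 = C(=O)CH=CH2; 12,13-epoxide; C9 dimethyl acetal)
Conditions: CH2=CHMgBr (3 equiv), THF, 0 °C to rt; cold aq. NH4Cl
Reagents that add atoms: vinylmagnesium bromide, C=C[Mg]Br
Why: Weinreb ketone synthesis stops at the ketone through the chelated tetrahedral intermediate, and the hindered ring epoxide is not opened by the Grignard reagent at this temperature.

Step 9
Reactants: 12 vinyl ketone
Product: 13 (2R)-allylic alcohol (C2–OH, C3=C4 vinyl; 12,13-epoxide; C9 dimethyl acetal)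
Conditions: (S)-2-methyl-CBS-oxazaborolidine (20 mol%), catecholborane, toluene, −78 °C; then MeOH, aq. NaHCO3
Reagents that add atoms: none
Why: Corey–Bakshi–Shibata reduction with the quaternary C1 as the large group and vinyl as the small group delivers hydride to the face that gives the (R)-carbinol at C2 under reagent control.

Step 10
Reactants: 13 (2R)-allylic alcohol
Product: 14 2,12-diol (C12–OH on the C2 face, C13=C14, C3=C4; C9 dimethyl acetal)
Conditions: LiNEt2 (from Et2NH and n-BuLi, 4 equiv), Et2O, 0 °C to rt; aq. NH4Cl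
Reagents that add atoms: none
Why: Lithium amide-mediated syn β-elimination of the epoxide removes the less hindered C14 methylene hydrogen rather than the tertiary C11 hydrogen, so the oxygen stays on C12 with its configuration and the alkene appears at C13=C14.

Step 11
Reactants: 14 2,12-diol
Product: 15 13,14-epoxy-2,12-diol (epoxide cis to C12–OH)
Conditions: VO(acac)2 (5 mol%), t-BuOOH (1.1 equiv), CH2Cl2, 0 °C
Reagents that add atoms: tert-butyl hydroperoxide, CC(C)(C)OO
Why: Vanadium-catalysed hydroxyl-directed epoxidation transfers oxygen to the cyclic cis-alkene on the face of the C12 hydroxyl, and this alkene reacts much faster than the terminal vinyl group of the hindered C2 carbinol.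

Step 12
Reactants: 15 13,14-epoxy-2,12-diol
Product: 16 2,12-diacetate (cyclohexane fragment: C2–OAc with vinyl, C12–OAc, 13,14-epoxide, C9 dimethyl acetal)
Conditions: Ac2O, pyridine, DMAP, CH2Cl2, rt
Reagents that add atoms: acetic anhydride, CC(=O)OC(C)=O
Why: DMAP-catalysed acylation installs both acetates of the target in one operation on the two secondary alcohols.

Step 13
Reactants: 17 diethyl D-tartrate, (2S,3S)
Product: 18 diethyl (2S,3S)-2,3-bis(tert-butyldimethylsilyloxy)succinate
Conditions: TBSOTf, 2,6-lutidine, CH2Cl2, 0 °C to rt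
Reagents that add atoms: tert-butyldimethylsilyl triflate, CC(C)(C)[Si](C)(C)OS(=O)(=O)C(F)(F)F
Why: Silylation protects the threo diol that becomes C6/C7, with C6 in the configuration epimeric to the chloride of the target.

Step 14
Reactants: 18 diethyl (2S,3S)-2,3-bis(tert-butyldimethylsilyloxy)succinate
Product: 19 (2S,3S)-N,N'-dimethoxy-N,N'-dimethyl-2,3-bis(tert-butyldimethylsilyloxy)succinamide
Conditions: MeNHOMe·HCl, i-PrMgCl, THF, −20 to 0 °C
Reagents that add atoms: N,O-dimethylhydroxylamine hydrochloride, CNOC.Cl
Why: Magnesium amide aminolysis converts both esters to Weinreb amides and keeps the C2 symmetry, so the next mono-addition gives a single product.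

Step 15
Reactants: 19 bis-Weinreb amide
Product: 20 keto amide (C16H3–C5(=O)–C6(OTBS)–C7(OTBS)–C8(=O)N(OMe)Me)
Conditions: MeMgBr (1.1 equiv), THF, −78 to −20 °C; aq. NH4Cl
Reagents that add atoms: methylmagnesium bromide, C[Mg]Br
Why: Weinreb ketone synthesis with one equivalent of Grignard reagent stops at the mono-adduct, because the magnesium-chelated tetrahedral intermediate survives until work-up.

Step 16
Reactants: 20 keto amide
Product: 21 enol triflate amide (C16H2=C5(OTf)–C6(OTBS)–C7(OTBS)–C8(=O)N(OMe)Me)
Conditions: KN(SiMe3)2, PhNTf2, THF, −78 °C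
Reagents that add atoms: N-phenylbis(trifluoromethanesulfonimide), O=S(=O)(N(c1ccccc1)S(=O)(=O)C(F)(F)F)C(F)(F)F
Why: Kinetic deprotonation of the methyl group rather than the hindered silyloxy methine, followed by O-triflation, gives the 1,1-disubstituted enol triflate that carries the future exocyclic methylene.

Step 17
Reactants: 21 enol triflate amide; 22 methyl propanoate
Product: 24 β-keto ester enol triflate (tartrate fragment, C17 epimer mixture), via lithium enolate 23 (not isolated)
Conditions: 22, LiN(i-Pr)2 (from i-Pr2NH and n-BuLi), THF, −78 °C; then 21, −78 to −40 °C; aq. NH4Cl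
Reagents that add atoms: none
Why: Claisen-type acylation of the ester enolate by the Weinreb amide gives the β-keto ester after work-up, and the enol triflate is inert to the enolate at low temperature.

Step 18
Reactants: 16 2,12-diacetate; 24 β-keto ester enol triflate
Product: 26 coupled acetal (C4–C5 joined; C9 dimethyl acetal; C8 ketone; C19 methyl ester), via alkylborane 25 (not isolated)
Conditions: 16, 9-BBN, THF, rt; then 24, Pd(dppf)Cl2 (10 mol%), AsPh3, 3 M aq. K3PO4, DMF, rt
Reagents that add atoms: 9-borabicyclo[3.3.1]nonane, B1C2CCCC1CCC2 (boron is carried only in intermediate 25)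
Why: B-alkyl Suzuki–Miyaura coupling: anti-Markovnikov hydroboration of the terminal vinyl group puts boron on C4, and palladium-catalysed coupling with the enol triflate forms C4–C5, conditions known to tolerate acetates, an epoxide and a β-keto ester.

Step 19
Reactants: 26 coupled acetal
Product: 27 keto aldehyde (C9 aldehyde, C8 ketone of the β-keto ester, C6/C7 bis-TBS ether, 2,12-diacetate, 13,14-epoxide)
Conditions: PPTS, acetone/H2O (10:1), 45 °C
Reagents that add atoms: water, O
Why: Mild acid-catalysed acetal hydrolysis unmasks the C9 aldehyde while the secondary TBS ethers, the acetates and the hindered epoxide survive.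

Step 20
Reactants: 27 keto aldehyde
Product: 28 ten-membered 8,9-diol ester (C8 tertiary OH bearing the C17 ester side chain, C9 secondary OH, C6/C7 bis-TBS ether)
Conditions: SmI2 (3 equiv, 0.1 M in THF), t-BuOH (2 equiv), THF, −78 to −20 °C, 27 added over 6 h to 0.002 M; cold aq. NaHCO3
Reagents that add atoms: none
Why: Single-electron transfer from SmI2 to the C9 aldehyde gives a ketyl that adds to the C8 ketone, which samarium holds between the ketone oxygen and the C19 ester carbonyl; a second electron and tert-butanol deliver the diol, which is the samarium diiodide pinacol coupling of keto aldehydes and β-keto esters, known also for medium and large rings. The ten-membered carbocycle closes by attack of the C9 radical carbon on the exocyclic C8=O (10-exo-trig) under high dilution. C8 and C9 are set together, and the trivalent samarium that bridges O8 and O9 in the bond-forming step should make the diol cis. The face of the C8 ketone should be fixed by additional coordination of the C7 silyloxy oxygen, which places O7, O8 and O9 on one side of the new ring as the target requires, and the C9 face should follow from addition anti to the C10–C1 bond of the cyclohexane. The step needs ketyl addition to outrun reductive loss of the C7 oxygen next to the ketone and lactonization of the C9 alkoxide onto C19, which is sought by low temperature, the absence of HMPA, a proton source and a cold quench.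

Step 21
Reactants: 28 ten-membered 8,9-diol ester
Product: 29 8,9-acetonide
Conditions: 2-methoxypropene, PPTS (cat.), CH2Cl2, 0 °C
Reagents that add atoms: 2-methoxypropene, C=C(C)OC
Why: Acid-catalysed ketalization of the only free (cis) diol removes the C9 hydroxyl as a competitor for lactonization and blocks retro-aldol cleavage at C8–C17.

Step 22
Reactants: 29 8,9-acetonide
Product: 31 hydroxy γ-lactone (C7–O–C19 lactone, free C6–OH, 8,9-acetonide, C17 epimer mixture), via diol ester 30 (not isolated)
Conditions: HF·pyridine, pyridine, THF, 0 °C to rt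
Reagents that add atoms: none
Why: Fluoride-mediated desilylation frees C6–OH and C7–OH, and the C7 hydroxyl closes the five-membered lactone onto the methyl ester in preference to the six-membered alternative from C6–OH (lactonization by transesterification).

Step 23
Reactants: 31 hydroxy γ-lactone (C17 epimer mixture)
Product: 32 (17R)-hydroxy γ-lactone
Conditions: DBU (0.3 equiv), toluene, rt
Reagents that add atoms: none
Why: Base-mediated epimerization through the lactone enolate should converge on the more stable C17 epimer, with the methyl group cis to O8 and trans to the bulkier C9 branch on the lactone ring, as in the target.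

Step 24
Reactants: 32 (17R)-hydroxy γ-lactone
Product: 33 (6S)-chloride 8,9-acetonide
Conditions: PPh3, Cl3CCOCCl3, CH2Cl2, −20 to 0 °C
Reagents that add atoms: hexachloroacetone, ClC(Cl)(Cl)C(=O)C(Cl)(Cl)Cl
Why: Appel-type chlorination with triphenylphosphine and hexachloroacetone converts the only free (allylic) alcohol into the chloride by SN2 displacement of the oxyphosphonium group, with inversion at C6 and little allylic transposition.

Step 25
Reactants: 33 (6S)-chloride 8,9-acetonide
Product: 34 CNP0242711.1 (target)
Conditions: AcOH/H2O (4:1), 40 °C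
Reagents that add atoms: none
Why: Mild aqueous acid hydrolysis of the acetonide frees the 8,9-diol under conditions that the acetates, the lactone, the hindered epoxide and the secondary allylic chloride should survive.

## Compound list

1 | 2,2-dimethoxyacetaldehyde | COC(OC)C=O | starting material
2 | ethyl 2-(triphenylphosphoranylidene)propanoate | CCOC(=O)C(C)=P(c1ccccc1)(c1ccccc1)c1ccccc1 | starting material
3 | ethyl (E)-4,4-dimethoxy-2-methylbut-2-enoate | CCOC(=O)/C(C)=C/C(OC)OC | intermediate
4 | ethyl (E)-2-methyl-4-oxobut-2-enoate | CCOC(=O)/C(C)=C/C=O | intermediate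
5 | (E)-penta-1,3-diene | C/C=C/C=C | starting material
6 | ethyl (1S,5S,6S)-6-formyl-1,5-dimethylcyclohex-3-ene-1-carboxylate | CCOC(=O)[C@]1(C)[C@H]([C@@H](C)C=CC1)C=O | intermediate
7 | ethyl (1S,5S,6S)-6-(dimethoxymethyl)-1,5-dimethylcyclohex-3-ene-1-carboxylate | CCOC(=O)[C@]1(C)[C@H]([C@@H](C)C=CC1)C(OC)OC | intermediate
8 | (1S,5S,6S)-6-(dimethoxymethyl)-1,5-dimethylcyclohex-3-ene-1-carboxylic acid | OC(=O)[C@]1(C)[C@H]([C@@H](C)C=CC1)C(OC)OC | intermediate
9 | iodolactone, 2-(dimethoxymethyl)-4-iodo-1,3-dimethyl-6-oxabicyclo[3.2.1]octan-7-one | COC(OC)[C@H]1[C@@H](C)[C@@H](I)[C@H]2C[C@]1(C)C(=O)O2 | intermediate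
10 | iodohydrin Weinreb amide (C13–OH, C12–I anti) | CON(C)C(=O)[C@@]1(C)C[C@@H](O)[C@H](I)[C@H](C)[C@@H]1C(OC)OC | intermediate (not isolated)
11 | epoxy Weinreb amide (12,13-epoxide on the C2 face) | CON(C)C(=O)[C@@]1(C)C[C@H]2O[C@H]2[C@H](C)[C@@H]1C(OC)OC | intermediate
12 | vinyl ketone (C2 ketone, 12,13-epoxide, C9 acetal) | C=CC(=O)[C@@]1(C)C[C@H]2O[C@H]2[C@H](C)[C@@H]1C(OC)OC | intermediate
13 | (2R)-allylic alcohol (12,13-epoxide, C9 acetal) | C=C[C@@H](O)[C@@]1(C)C[C@H]2O[C@H]2[C@H](C)[C@@H]1C(OC)OC | intermediate
14 | 2,12-diol with C13=C14 | C=C[C@@H](O)[C@@]1(C)C=C[C@@H](O)[C@H](C)[C@@H]1C(OC)OC | intermediate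
15 | 13,14-epoxy-2,12-diol | C=C[C@@H](O)[C@@]1(C)[C@H]2O[C@H]2[C@@H](O)[C@H](C)[C@@H]1C(OC)OC | intermediate
16 | 2,12-diacetate (cyclohexane fragment) | C=C[C@@H](OC(C)=O)[C@@]1(C)[C@H]2O[C@H]2[C@@H](OC(C)=O)[C@H](C)[C@@H]1C(OC)OC | intermediate
17 | diethyl D-tartrate, (2S,3S) | CCOC(=O)[C@@H](O)[C@H](O)C(=O)OCC | starting material
18 | diethyl (2S,3S)-2,3-bis(tert-butyldimethylsilyloxy)succinate | CCOC(=O)[C@@H](O[Si](C)(C)C(C)(C)C)[C@H](O[Si](C)(C)C(C)(C)C)C(=O)OCC | intermediate
19 | (2S,3S)-N,N'-dimethoxy-N,N'-dimethyl-2,3-bis(tert-butyldimethylsilyloxy)succinamide | CON(C)C(=O)[C@@H](O[Si](C)(C)C(C)(C)C)[C@H](O[Si](C)(C)C(C)(C)C)C(=O)N(C)OC | intermediate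
20 | keto amide (C5 methyl ketone, C8 Weinreb amide) | CC(=O)[C@@H](O[Si](C)(C)C(C)(C)C)[C@H](O[Si](C)(C)C(C)(C)C)C(=O)N(C)OC | intermediate
21 | enol triflate amide | C=C(OS(=O)(=O)C(F)(F)F)[C@@H](O[Si](C)(C)C(C)(C)C)[C@H](O[Si](C)(C)C(C)(C)C)C(=O)N(C)OC | intermediate
22 | methyl propanoate | CCC(=O)OC | starting material
23 | lithium enolate of methyl propanoate | [Li+].CC=C(OC)[O-] | intermediate (not isolated)
24 | β-keto ester enol triflate (tartrate fragment, C17 epimer mixture) | C=C(OS(=O)(=O)C(F)(F)F)[C@@H](O[Si](C)(C)C(C)(C)C)[C@H](O[Si](C)(C)C(C)(C)C)C(=O)C(C)C(=O)OC | intermediate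
25 | B-alkyl-9-BBN from 16 (boron on C4) | B1(C2CCCC1CCC2)CC[C@@H](OC(C)=O)[C@@]1(C)[C@H]2O[C@H]2[C@@H](OC(C)=O)[C@H](C)[C@@H]1C(OC)OC | intermediate (not isolated)
26 | coupled acetal | C=C(CC[C@@H](OC(C)=O)[C@@]1(C)[C@H]2O[C@H]2[C@@H](OC(C)=O)[C@H](C)[C@@H]1C(OC)OC)[C@@H](O[Si](C)(C)C(C)(C)C)[C@H](O[Si](C)(C)C(C)(C)C)C(=O)C(C)C(=O)OC | intermediate
27 | keto aldehyde (precursor of the key step) | C=C(CC[C@@H](OC(C)=O)[C@@]1(C)[C@H]2O[C@H]2[C@@H](OC(C)=O)[C@H](C)[C@@H]1C=O)[C@@H](O[Si](C)(C)C(C)(C)C)[C@H](O[Si](C)(C)C(C)(C)C)C(=O)C(C)C(=O)OC | intermediate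
28 | ten-membered 8,9-diol ester (product of the key step) | C=C1CC[C@@H](OC(C)=O)[C@]2(C)[C@H]([C@@H](C)[C@H](OC(C)=O)[C@@H]3O[C@@H]32)[C@@H](O)[C@](O)(C(C)C(=O)OC)[C@@H](O[Si](C)(C)C(C)(C)C)[C@@H]1O[Si](C)(C)C(C)(C)C | intermediate
29 | 8,9-acetonide | C=C1CC[C@@H](OC(C)=O)[C@]2(C)[C@H]([C@@H](C)[C@H](OC(C)=O)[C@@H]3O[C@@H]32)[C@H]2OC(C)(C)O[C@@]2(C(C)C(=O)OC)[C@@H](O[Si](C)(C)C(C)(C)C)[C@@H]1O[Si](C)(C)C(C)(C)C | intermediate
30 | 6,7-diol ester 8,9-acetonide | C=C1CC[C@@H](OC(C)=O)[C@]2(C)[C@H]([C@@H](C)[C@H](OC(C)=O)[C@@H]3O[C@@H]32)[C@H]2OC(C)(C)O[C@@]2(C(C)C(=O)OC)[C@@H](O)[C@@H]1O | intermediate (not isolated)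
31 | hydroxy γ-lactone 8,9-acetonide (C17 epimer mixture) | C=C1CC[C@@H](OC(C)=O)[C@]2(C)[C@H]([C@@H](C)[C@H](OC(C)=O)[C@@H]3O[C@@H]32)[C@H]4OC(C)(C)O[C@]45C(C)C(=O)O[C@H]5[C@@H]1O | intermediate
32 | (17R)-hydroxy γ-lactone 8,9-acetonide | C=C1CC[C@@H](OC(C)=O)[C@]2(C)[C@H]([C@@H](C)[C@H](OC(C)=O)[C@@H]3O[C@@H]32)[C@H]4OC(C)(C)O[C@]45[C@@H](C)C(=O)O[C@H]5[C@@H]1O | intermediate
33 | (6S)-chloride 8,9-acetonide | C=C1CC[C@@H](OC(C)=O)[C@]2(C)[C@H]([C@@H](C)[C@H](OC(C)=O)[C@@H]3O[C@@H]32)[C@H]4OC(C)(C)O[C@]45[C@@H](C)C(=O)O[C@H]5[C@H]1Cl | intermediate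
34 | CNP0242711.1, (1S,2R,6S,7R,8R,9R,10S,11R,12S,13S,14R,17R) | C=C1CC[C@@H](OC(C)=O)[C@]2(C)[C@H]([C@@H](C)[C@H](OC(C)=O)[C@@H]3O[C@@H]32)[C@@H](O)[C@]2(O)[C@@H](C)C(=O)O[C@H]2[C@H]1Cl | target

## Step count and risks

Total step count: 25. Longest linear sequence: 20 steps (steps 1–12 and 18–25); steps 13–17 form the second branch.

Steps most likely to fail:

Step 20 (pinacol macrocyclization). The ketyl may fail to close the ten-membered ring and give reduced or intermolecularly coupled material. The C7 oxygen next to the ketone may be lost reductively, the C9 alkoxide may lactonize onto C19, or the wrong faces of the two carbonyls may combine. The fallback sets out from 27 and returns at 28: the coupling is moved from a chelate-organized samarium ketyl addition in solution to a McMurry-type pinacol coupling on low-valent titanium (TiCl3(DME)1.5, Zn–Cu couple, DME, 0 °C, slow addition). In that reaction both carbonyls are bound to the titanium surface before C–C bond formation, and at this temperature the reaction stops at the diol; whether the epoxide survives low-valent titanium at 0 °C is an open point of this fallback. It makes no new compound (F0).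

Step 24 (chlorination at C6). Chloride may attack the exocyclic methylene carbon (allylic transposition), the oxyphosphonium intermediate may eliminate, or backside attack inside the ring may be too slow. The fallback sets out from 32 and returns at 33: activation and substitution are separated. The alcohol is converted with MsCl and Et3N in CH2Cl2 at −20 °C into the isolable allylic mesylate F1, which is displaced with LiCl in DMF at 0 °C under SN2 conditions chosen independently of the activation step.

Step 3 (enantioselective Diels–Alder). The β,β-disubstituted enal may react slowly, the diene may polymerize under the strong Lewis acid, or enantio- and endo-selectivity may be low. The fallback sets out from 4 and 5 and returns at 8: the cycloaddition is run without a chiral catalyst (EtAlCl2, CH2Cl2, −78 °C) to give 6 together with its enantiomer, ent-6 F2. Steps 4 and 5 are applied unchanged and give 7 and 8 together with ent-7 F3 and ent-8 F4. The racemic acid is then resolved by crystallization of the 1-phenylethylammonium salt of 8, salt F5, from which 1 M KHSO4 releases 8; which enantiomer of the amine gives the less soluble salt with 8 would have to be established.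

## Further compounds

F0 | step 20 | none | none
F1 | step 24 | C6 mesylate of 32 | C=C1CC[C@@H](OC(C)=O)[C@]2(C)[C@H]([C@@H](C)[C@H](OC(C)=O)[C@@H]3O[C@@H]32)[C@H]4OC(C)(C)O[C@]45[C@@H](C)C(=O)O[C@H]5[C@@H]1OS(C)(=O)=O
F2 | step 3 | ent-6, ethyl (1R,5R,6R)-6-formyl-1,5-dimethylcyclohex-3-ene-1-carboxylate | CCOC(=O)[C@@]1(C)[C@@H]([C@H](C)C=CC1)C=O
F3 | step 3 | ent-7, ethyl (1R,5R,6R)-6-(dimethoxymethyl)-1,5-dimethylcyclohex-3-ene-1-carboxylate | CCOC(=O)[C@@]1(C)[C@@H]([C@H](C)C=CC1)C(OC)OC
F4 | step 3 | ent-8, (1R,5R,6R)-6-(dimethoxymethyl)-1,5-dimethylcyclohex-3-ene-1-carboxylic acid | OC(=O)[C@@]1(C)[C@@H]([C@H](C)C=CC1)C(OC)OC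
F5 | step 3 | 1-phenylethylammonium salt of 8 (amine as a single enantiomer, its hand not drawn) | CC([NH3+])c1ccccc1.[O-]C(=O)[C@]1(C)[C@H]([C@@H](C)C=CC1)C(OC)OC
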